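The zeta flask, which is the flask asked about, falls from 27.6 % to 3.5 % of target between 2.50 min and 5.00 min. That fall gives the tail constant, the logarithmic loss of target per minute over the last two readings: 0.826 /min, as read.

- zeta: substrate 0.80 M; solid partner 0.96 M; the very flask that is asked about, followed so far
- flask: substrate 0.80 M; solid partner 0.960 M; time 15 min

zeta run (percent of the substrate charged)

| time / min | target / % |
|---|---|
| 0.417 | 7.8 |
| 0.667 | 18.5 |
| 1.33 | 38.3 |
| 2.50 | 27.6 |
| 5.00 | 3.5 |

(scatter of a reading: 0.5 percentage points)

* when, up to 15 min, the flask holds most target
* the amount of target, in percent of the substrate charged, at that time
* earliest time at which at least nineteen twentieths of that best amount are there, in min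
* latest time at which they still are, in min

- solid partner is a solid; its amount is given per volume of the solution
- at the start none of the solid partner is in solution

The ladder of times in the zeta flask starts with the lag. None of the solid partner is in solution at the start, and the gain of target quickens from 0.187 /min of the charge up to 0.417 min to 0.428 /min up to 0.667 min. The next rung is the tail half-life, 0.839 min. The top rung is the allowed 15 min, which is much longer than that half-life and holds 17.9 of them. So the maximum lies early, near the reading of 38.3 % at 1.33 min, the highest of the run.

This reading needs a small correction, not a full model. Taking the tail constant as a first-order loss, which is an assumption of this reckoning, target at its top is made as fast as it is lost, and that loss is the tail constant times the target present. At the reading of 1.33 min, my reckoning puts that rate near 0.253 M/min.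

The forecast gives 39.5 % (range 38.3 % to 42.5 %) at 1.55 min (range 1.35 min to 1.75 min), with the window from 1.22 min (range 1.05 min to 1.33 min) to 1.92 min (range 1.7 min to 2.15 min). Its ground is the same balance: “The maximum comes where formation equals loss”.

    target → over-reaction product (k = 0.0160 /s)
    open intermediate + second intermediate → target (k = 0.0730 /M/s)
    fresh partner → second intermediate (k = 0.0480 /s)
    solid partner ⇌ fresh partner, rate k4*(cs4 - [fresh partner]) while solid is left; crystals form when [fresh partner] > cs4 (solubility = 0.410 M, k = 0.0700 /s)
    substrate → open intermediate (k = 0.660 /s)

The flask gives 40.1 % at 1.52 min, with the window from 1.27 min to 1.81 min. That best stands 1.8 percentage points above the reading at 1.33 min. At the top, over-reaction product holds 31.0 % of the substrate charged and open intermediate 29.0 %. The tail half-life of 0.839 min, as read, is longer than the 0.72 min of target by its passing into over-reaction product alone. Carried on from the 1.95 % of target at 6.06 min, the tail constant gives 0.594 % at 7.50 min, and the flask holds 0.657 % there.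

All runs are simulated with constants of no real substance; the scatter is artificial.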